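All runs come from a simulation with constants of no real substance.

A tris adduct holds 3 coupling partners, so in epsilon, with 0.0192 M of partner fed over 1.0 min to 0.016 M of waiting substrate, tris adduct can stand at the end if about 0.00640 M of substrate is still there to take up the partner.

| flask | substrate | coupling partner | remark | time |
|---|---|---|---|---|
| Monday's | 0.016 M | 0.0192 M | run made earlier |  |
| Saturday's | 0.016 M | 0.0096 M | run made earlier |  |
| Wednesday's | 0.016 M | 0.014 M | run made earlier |  |
| Thursday's | 0.0080 M | 0.0192 M | run made earlier |  |
| epsilon | 0.016 M | 0.0192 M (fed, over 1.0 min) | all else is in the flask from the start; the feed brings no volume worth counting | 2.5 min |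
| beta | 0.016 M (fed, over 6.0 s) | 0.0192 M | all else is in the flask from the start; the feed brings no volume worth counting | 2.5 min |
| theta | 0.016 M (fed, over 1.0 min) | 0.0192 M | all else is in the flask from the start; the feed brings no volume worth counting | 2.5 min |
| eta | 0.016 M | 0.0192 M (in portions, 2, over 1.0 min) | first portion at the start, last at 1.0 min | 2.5 min |
| alpha | 0.016 M | 0.0192 M | everything together at the start | 2.5 min |

| run | time / s | tris adduct / % | bis adduct / % | substrate / % |
|---|---|---|---|---|
| Monday's | 10.0 | 13.8 | 28.1 | 11.2 |
| Monday's | 12.0 | 14.3 | 26.8 | 9.5 |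
| Monday's | 15.0 | 14.5 | 27.2 | 8.1 |
| Monday's | 25.0 | 14.6 | 28.1 | 3.7 |
| Monday's | 40.0 | 13.4 | 28.8 | 1.9 |
| Monday's | 60.0 | 13.9 | 27.7 | 0.1 |
| Monday's | 90.0 | 13.7 | 28.1 | 0.2 |
| Saturday's | 15.0 | 2.9 | 13.9 | 14.6 |
| Saturday's | 30.0 | 3.4 | 14.2 | 7.6 |
| Saturday's | 50.0 | 3.6 | 14.0 | 4.0 |
| Saturday's | 60.0 | 2.9 | 14.7 | 2.9 |
| Saturday's | 80.0 | 2.9 | 15.1 | 2.1 |
| Saturday's | 90.0 | 3.4 | 14.8 | 1.2 |
| Saturday's | 120 | 3.2 | 14.5 | 1.0 |
| Wednesday's | 10.0 | 7.2 | 20.6 | 15.0 |
| Wednesday's | 20.0 | 7.1 | 22.4 | 9.1 |
| Wednesday's | 30.0 | 6.9 | 21.4 | 4.8 |
| Wednesday's | 50.0 | 6.7 | 21.4 | 2.1 |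
| Wednesday's | 80.0 | 7.6 | 22.0 | 0.8 |
| Wednesday's | 90.0 | 7.8 | 21.8 | 0.2 |
| Wednesday's | 120 | 7.7 | 22.0 | 0 |
| Thursday's | 25.0 | 48.9 | 22.1 | 0.9 |
| Thursday's | 50.0 | 50.4 | 19.8 | 0.6 |
| Thursday's | 80.0 | 50.9 | 18.7 | 0.6 |
| Thursday's | 90.0 | 51.3 | 18.3 | 0 |
| Thursday's | 120 | 50.0 | 18.4 | 0 |

(standard deviation of a reading: 0.5 percentage points)

- the flask with the highest amount of tris adduct, in percent of the substrate charged ("all alike" if they lie within 1.5 percentage points) (epsilon / beta / theta / eta / alpha / all alike)
- final tris adduct, as a percentage of the substrate charged, in epsilon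
- final tris adduct, as a percentage of the substrate charged, in beta
- final tris adduct, as a percentage of the substrate charged, in theta
- final tris adduct, as a percentage of the substrate charged, in eta
- final tris adduct, as a percentage of the substrate charged, in alpha

- percent here means substrate units held: one self-condensation product counts as two
- steps that have been proposed: coupling partner + bis adduct -> tris adduct + by-product; substrate + by-product -> side product; coupling partner + tris adduct -> tetra adduct + by-product; 2 substrate -> self-condensation product; substrate + coupling partner -> first product + by-product; coupling partner + first product -> bis adduct + by-product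

In Saturday's run the tris and bis readings stand level from 15.0 s while substrate keeps falling. That fall runs at 0.0435 s⁻¹ around a mean substrate of 0.00178 M, then at 0.0321 s⁻¹ around 9.28 × 10⁻⁴ M. A steady pseudo-first-order loss to by-product cancels in the difference, and the slope leaves the self-loss constant g, a rough reading of 13.5 M⁻¹ s⁻¹.

Left alone, substrate S falls at g[S]², while partner arrives at 3.20 × 10⁻⁴ M s⁻¹. Take as caught, c, the substrate standing when these two rates meet. If each partner caught one substrate, c would be 0.00487 M, which leaves 3.94 partners per substrate caught. Going round again, Monday's final readings, with the charged partner reckoned as held by first product, bis and tris, show 1.86 partners per substrate taken up. So the arrival of new catches slows, and c becomes 0.00357 M. The load, partners fed per substrate caught, is then 5.38. The opposite outcome needs a load of 3, but epsilon stands above that, and above 4 too. This reckoning therefore puts epsilon's tris adduct at a few percent, with tetra adduct ahead of it.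

The forecast named eta and gave 19%, 16%, 21%, 23% and 14% for epsilon, beta, theta, eta and alpha, saying “Theta and epsilon reach similar averages but with broader distributions and more tetra.”

    coupling partner + bis adduct → tris adduct + by-product (k = 26.0 M⁻¹ s⁻¹)
    substrate + by-product → side product (k = 2.40 M⁻¹ s⁻¹)
    coupling partner + tris adduct → tetra adduct + by-product (k = 4.70 M⁻¹ s⁻¹)
    2 substrate → self-condensation product (k = 6.90 M⁻¹ s⁻¹)
    substrate + coupling partner → first product + by-product (k = 34.0 M⁻¹ s⁻¹)
    coupling partner + first product → bis adduct + by-product (k = 54.0 M⁻¹ s⁻¹)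

Tris adduct comes to 3.14% in epsilon, 16.6% in beta, 18.3% in theta, 26.3% in eta and 14.3% in alpha, so eta stands highest. Epsilon holds 71.1% as self-condensation product and 22.4% as tetra adduct at 2.50 min. Epsilon's tris and tetra adducts together give a load of 4.70 partners fed per substrate held, with 17.5% of the partner's own charge still unused.

For the neighbour of eta charged with 0.0048 M of coupling partner, the first portion is reckoned to catch 0.00129 M and the substrate awaiting the last portion to add 0.00115 M, so the load is 1.97, below 3. That neighbour flask computes to 3.25% tris adduct beside 7.52% bis adduct.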